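**Plan**

1. Numbering used in all names: five-membered ring C1 (bears methyl C15)–C2–C3–C4 (isopropyl carbinol)–C5; seven-membered ring C1–C5–C6 (ester)–C7–C8 (=C14H2)–C9 (carbinol)–C10.
2. Retrosynthesis: the ester C6–O bond, the C8=C14 bond (methylenation of a C9 ketone) and the C5–H/C6–O pair (hydroboration of a C5=C6 alkene) are cut first, then C1–C5 and C6–C7 together.
3. Enabling feature: C1–C10–C9–C8–C7 of the seven-membered ring is a five-carbon unit (alkene C1=C10 plus cyclopropane C9/C8/C7), C5–C6 is a two-carbon unit (alkyne), and C2–C3–C4 of the five-membered ring is the three-atom tether between them, so one (5+2) cycloaddition closes both rings.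
4. Forward: (S)-terpinen-4-ol is ring-opened to a chain with a C1 methyl ketone and a C6 aldehyde; C10–C9 are added by olefination, C8–C7 by cyclopropanation, the aldehyde becomes the alkyne, both rings then form in one step, and C5/C6, C14 and C9 are adjusted last.
5. Stereochemistry: C4 comes from terpinen-4-ol; C1 is relayed from C4 in the cycloaddition; C5 and C6 arise by syn hydroboration anti to the C15 methyl; C9 by hydride attack anti to the same methyl.

Key step: step 9

Assumption: commercial (S)-(+)-terpinen-4-ol is taken as enantiomerically pure enough to carry the absolute configuration; bicyclic names use the numbering of the plan, not systematic bicyclo numbering.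

**Route**

Step 1
Reactants: 1 (S)-terpinen-4-ol
Product: 2 (S)-terpinen-4-ol triethylsilyl ether
Conditions: TESOTf, 2,6-lutidine, CH2Cl2, 0 °C → rt
Reagents that add atoms: triethylsilyl trifluoromethanesulfonate, CC[Si](CC)(CC)OS(=O)(=O)C(F)(F)F
Why: Silylation of a hindered tertiary alcohol with a silyl triflate and a hindered pyridine base is standard and masks the carbinol before the ring is opened, without touching the stereocentre.

Step 2
Reactants: 2 (S)-terpinen-4-ol triethylsilyl ether
Product: 4 (S)-6-oxo-3-(propan-2-yl)-3-(triethylsilyloxy)heptanal (keto aldehyde), via secondary ozonide 3 (not isolated)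
Conditions: O3, CH2Cl2, −78 °C; then PPh3, −78 °C → rt
Reagents that add atoms: ozone, [O-][O+]=O
Why: Ozonolysis with reductive work-up cleaves the only alkene to the methyl ketone (future C1/C15) and the aldehyde (future C6), while the quaternary C4 centre is carried through unchanged.

Step 3
Reactants: 4 (S)-6-oxo-3-(propan-2-yl)-3-(triethylsilyloxy)heptanal
Product: 5 (S)-7,7-dimethoxy-5-(propan-2-yl)-5-(triethylsilyloxy)heptan-2-one (keto acetal)
Conditions: HC(OMe)3, CeCl3·7H2O (cat.), MeOH, rt
Reagents that add atoms: trimethyl orthoformate, COC(OC)OC; methanol, CO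
Why: Acetalization with trimethyl orthoformate under CeCl3 catalysis is selective for aldehydes over ketones, so only the aldehyde is masked and the ketone stays free for olefination.

Step 4
Reactants: 5 (S)-7,7-dimethoxy-5-(propan-2-yl)-5-(triethylsilyloxy)heptan-2-one; 6 triethyl phosphonoacetate
Product: 7 ethyl (2E,6S)-8,8-dimethoxy-3-methyl-6-(propan-2-yl)-6-(triethylsilyloxy)oct-2-enoate
Conditions: NaH, THF, 0 °C → 50 °C
Reagents that add atoms: none
Why: Horner–Wadsworth–Emmons olefination of a methyl ketone with a phosphonoacetate anion should favour the E enoate (ester trans to the longer chain), the minor Z isomer being removed by chromatography.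

Step 5
Reactants: 7 ethyl (2E,6S)-8,8-dimethoxy-3-methyl-6-(propan-2-yl)-6-(triethylsilyloxy)oct-2-enoate
Product: 8 1-[(1E,5S)-7,7-dimethoxy-2-methyl-5-(propan-2-yl)-5-(triethylsilyloxy)hept-1-en-1-yl]cyclopropan-1-ol
Conditions: EtMgBr (3 equiv, slow addition), Ti(OiPr)4 (0.3 equiv), THF, 0 °C → rt; aq NH4Cl
Reagents that add atoms: ethylmagnesium bromide, CC[Mg]Br
Why: Kulinkovich cyclopropanation (a titanacyclopropane from EtMgBr and Ti(OiPr)4 acting as a 1,2-dicarbanion on the ester) is expected to tolerate a conjugated ester whose β-carbon is disubstituted and leaves the alkene geometry intact.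

Step 6
Reactants: 8 1-[(1E,5S)-7,7-dimethoxy-2-methyl-5-(propan-2-yl)-5-(triethylsilyloxy)hept-1-en-1-yl]cyclopropan-1-ol
Product: 9 tert-butyldimethylsilyl ether of 8
Conditions: TBSCl, imidazole, DMF, rt
Reagents that add atoms: tert-butyldimethylsilyl chloride, CC(C)(C)[Si](C)(C)Cl
Why: Silylation of the cyclopropanol with a silyl chloride and imidazole is routine, and a silyl triflate is avoided because it would attack the dimethyl acetal.

Step 7
Reactants: 9 tert-butyldimethylsilyl ether of 8
Product: 10 (3S,6E)-7-[1-(tert-butyldimethylsilyloxy)cyclopropyl]-6-methyl-3-(propan-2-yl)-3-(triethylsilyloxy)hept-6-enal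
Conditions: PPTS (cat.), acetone/H2O, 40 °C
Reagents that add atoms: water, O
Why: Mild acid-catalysed acetal hydrolysis of the unhindered dimethyl acetal should free the aldehyde without touching the tertiary silyl ether or the siloxycyclopropane.

Step 8
Reactants: 10 (3S,6E)-7-[1-(tert-butyldimethylsilyloxy)cyclopropyl]-6-methyl-3-(propan-2-yl)-3-(triethylsilyloxy)hept-6-enal
Product: 12 (3R,6E)-7-[1-(tert-butyldimethylsilyloxy)cyclopropyl]-6-methyl-3-(propan-2-yl)-3-(triethylsilyloxy)hept-6-en-1-yne, via alkenyl nonaflate 11 (not isolated)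
Conditions: C4F9SO2F, P2-Et phosphazene base, DMF, −30 °C → rt
Reagents that add atoms: none
Why: Enol sulfonate formation–elimination: the phosphazene base enolizes the aldehyde, the enolate is trapped on oxygen by the sulfonyl fluoride, and a second equivalent of base eliminates nonaflate to give the terminal alkyne with the same carbon count (the descriptor at C4 changes only because priorities change).

Step 9
Reactants: 12 (3R,6E)-7-[1-(tert-butyldimethylsilyloxy)cyclopropyl]-6-methyl-3-(propan-2-yl)-3-(triethylsilyloxy)hept-6-en-1-yne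
Product: 13 (1R,4R)-9-(tert-butyldimethylsilyloxy)-1-methyl-4-(propan-2-yl)-4-(triethylsilyloxy)bicyclo[5.3.0]deca-5,9-diene (C15 methyl cis to the C4 silyloxy group)
Conditions: [Rh(CO)2Cl]2 (5 mol %), toluene (0.02 M), 90 °C
Reagents that add atoms: none
Why: Monovalent rhodium binds the vinylcyclopropane and opens the C9–C7 bond to a σ-alkyl/π-allyl rhodacycle (trivalent rhodium) holding C1–C10–C9–C8–C7, the tethered alkyne inserts into the Rh–C1 bond (forming C1–C5), and C(sp2)–C(sp3) reductive elimination forms C6–C7, leaving the C5=C6 alkene and the C9=C10 silyl enol ether. The closest known reaction type is the rhodium-catalysed intramolecular (5+2) cycloaddition of alkyne-tethered vinylcyclopropanes, which is known for oxygen-substituted cyclopropanes and for alkenes that become quaternary ring-fusion carbons. The five-membered ring closes by 5-exo attack of alkyne carbon C5 on C1 (exo to both π-systems, allowed by the three-atom tether C2–C3–C4), and the seven-membered ring closes by reductive elimination from the eight-membered rhodacycle. The only new stereocentre, C1, is controlled by C4 through a 1,3-relay across C5: the far-reaching triethylsilyloxy group should take the exo position of the forming bicycle, away from the rhodium-bound C10–C9 unit, which puts the C15 methyl on its face and the isopropyl group on the face of C10 (1R). The step needs this facial selectivity and a preference for cycloaddition over alkyne oligomerization or cyclopropane isomerization; the latter is secured by the E alkene (tether trans to the cyclopropane), the 1-siloxy group that favours the reactive s-cis conformer, and high dilution, while the former rests on the C4 relay alone and is the least secured element, the C1 epimers being separable diastereomers.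

Step 10
Reactants: 13 (1R,4R)-9-(tert-butyldimethylsilyloxy)-1-methyl-4-(propan-2-yl)-4-(triethylsilyloxy)bicyclo[5.3.0]deca-5,9-diene
Product: 14 (1R,4R)-1-methyl-4-(propan-2-yl)-4-(triethylsilyloxy)bicyclo[5.3.0]dec-5-en-9-one
Conditions: TBAF, AcOH, THF, 0 °C
Reagents that add atoms: none
Why: Fluoride-mediated desilylation cleaves the silyl enol ether far faster than the hindered tertiary alkyl silyl ether, and the buffered enolate is protonated at C10, which is not stereogenic.

Step 11
Reactants: 14 (1R,4R)-1-methyl-4-(propan-2-yl)-4-(triethylsilyloxy)bicyclo[5.3.0]dec-5-en-9-one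
Product: 15 9,9-ethylenedioxy ketal (1,3-dioxolane) of 14
Conditions: TMSOCH2CH2OTMS, TMSOTf (cat.), CH2Cl2, −78 → −20 °C
Reagents that add atoms: 1,2-bis(trimethylsilyloxy)ethane, C[Si](C)(C)OCCO[Si](C)(C)C
Why: Noyori ketalization under aprotic low-temperature conditions masks the ketone against borane without ionizing the allylic tertiary silyl ether or moving the C5=C6 double bond.

Step 12
Reactants: 15 9,9-ethylenedioxy ketal of 14
Product: 17 (1R,4R,5S,6S)-9,9-(ethylenedioxy)-1-methyl-4-(propan-2-yl)-4-(triethylsilyloxy)bicyclo[5.3.0]decan-6-ol (trans ring fusion; H-5 cis to the 6-hydroxyl), via C6 alkylborane 16 (not isolated)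
Conditions: BH3·THF (3 equiv), THF, 0 °C → rt; then NaOH, H2O2, 0 °C → rt
Reagents that add atoms: hydrogen peroxide, OO
Why: Hydroboration–oxidation adds boron to the less substituted C6 and hydrogen to C5 in a syn fashion, expected from the face opposite the C15 methyl and the C4 silyloxy group as for related ring-fusion alkenes next to an angular methyl, and oxidation with retention gives the trans-fused 5S,6S alcohol.

Step 13
Reactants: 18 4-hydroxybenzoic acid
Product: 20 4-(triisopropylsilyloxy)benzoic acid, via bis-silylated acid 19 (not isolated)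
Conditions: TIPSCl, imidazole, DMF, rt; then AcOH, THF/H2O, rt
Reagents that add atoms: triisopropylsilyl chloride, CC(C)[Si](Cl)(C(C)C)C(C)C
Why: Exhaustive silylation followed by selective hydrolysis of the labile silyl ester is the standard way to an O-silyl-protected hydroxybenzoic acid.

Step 14
Reactants: 17 (1R,4R,5S,6S)-9,9-(ethylenedioxy)-1-methyl-4-(propan-2-yl)-4-(triethylsilyloxy)bicyclo[5.3.0]decan-6-ol; 20 4-(triisopropylsilyloxy)benzoic acid
Product: 21 6-O-[4-(triisopropylsilyloxy)benzoyl] ester of 17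
Conditions: DCC, DMAP, CH2Cl2, rt
Reagents that add atoms: none
Why: Steglich esterification acylates the only free hydroxyl, the hindered secondary C6 alcohol, with retention of its configuration.

Step 15
Reactants: 21 6-O-[4-(triisopropylsilyloxy)benzoyl] ester of 17
Product: 22 (1R,4R,5S,6S)-1-methyl-9-oxo-4-(propan-2-yl)-4-(triethylsilyloxy)bicyclo[5.3.0]decan-6-yl 4-(triisopropylsilyloxy)benzoate
Conditions: PPTS, acetone/H2O, 50 °C
Reagents that add atoms: water, O
Why: Acid-catalysed ketal hydrolysis returns the C9 ketone, and the ester and both silyl ethers should tolerate pyridinium tosylate.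

Step 16
Reactants: 22 (1R,4R,5S,6S)-1-methyl-9-oxo-4-(propan-2-yl)-4-(triethylsilyloxy)bicyclo[5.3.0]decan-6-yl 4-(triisopropylsilyloxy)benzoate
Product: 23 C8=C9 trimethylsilyl enol ether of 22
Conditions: LiN(iPr)2 (LDA), TMSCl (in situ quench), THF, −78 °C
Reagents that add atoms: chlorotrimethylsilane, C[Si](C)(C)Cl
Why: Kinetic enolization takes the less hindered C8 hydrogen (C10 is neopentyl), and in-situ silylation traps the enolate before it can attack the C6 ester.

Step 17
Reactants: 23 C8=C9 trimethylsilyl enol ether of 22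
Product: 26 (1R,4R,5S,6S)-1-methyl-8-methylidene-9-oxo-4-(propan-2-yl)-4-(triethylsilyloxy)bicyclo[5.3.0]decan-6-yl 4-(triisopropylsilyloxy)benzoate, via Mannich base 24 (not isolated), via methiodide 25 (not isolated)
Conditions: CH2=NMe2+ I−, CH2Cl2, rt; then MeI; then DBU, rt
Reagents that add atoms: Eschenmoser's salt (dimethylmethylideneammonium iodide), C=[N+](C)C.[I-]
Why: Mannich reaction of the silyl enol ether with Eschenmoser's salt places the aminomethyl group at C8, and quaternization followed by Hofmann-type elimination of trimethylamine gives the exocyclic enone.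

Step 18
Reactants: 26 (1R,4R,5S,6S)-1-methyl-8-methylidene-9-oxo-4-(propan-2-yl)-4-(triethylsilyloxy)bicyclo[5.3.0]decan-6-yl 4-(triisopropylsilyloxy)benzoate
Product: 27 (1R,4R,5S,6S,9R)-9-hydroxy-1-methyl-8-methylidene-4-(propan-2-yl)-4-(triethylsilyloxy)bicyclo[5.3.0]decan-6-yl 4-(triisopropylsilyloxy)benzoate
Conditions: NaBH4, CeCl3·7H2O, MeOH, −78 → 0 °C
Reagents that add atoms: none
Why: Luche reduction is 1,2-selective for the enone, and hydride should add to C9 from the face opposite the C15 methyl (1,3 to the carbonyl), giving the 9R alcohol cis to that methyl.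

Step 19
Reactants: 27 (1R,4R,5S,6S,9R)-9-hydroxy-1-methyl-8-methylidene-4-(propan-2-yl)-4-(triethylsilyloxy)bicyclo[5.3.0]decan-6-yl 4-(triisopropylsilyloxy)benzoate
Product: 28 (1R,4R,5S,6S,9R)-4,9-dihydroxy-1-methyl-8-methylidene-4-(propan-2-yl)bicyclo[5.3.0]decan-6-yl 4-hydroxybenzoate (CNP0164257.2)
Conditions: TBAF, AcOH, THF, 0 °C → rt
Reagents that add atoms: none
Why: Fluoride-mediated desilylation cleaves the aryl silyl ether and the tertiary triethylsilyl ether in one operation, and the acetic acid buffer should keep the benzoate and the allylic alcohol intact.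

**Compound list**

1 | (S)-terpinen-4-ol | CC1=CC[C@](O)(C(C)C)CC1 | starting material
2 | (S)-terpinen-4-ol triethylsilyl ether | CC1=CC[C@](O[Si](CC)(CC)CC)(C(C)C)CC1 | intermediate
3 | secondary ozonide of 2 (1,2,4-trioxolane across the former C=C, mixture at the two new centres) | CC12CC[C@@](O[Si](CC)(CC)CC)(C(C)C)CC(OO1)O2 | intermediate
4 | (S)-6-oxo-3-(propan-2-yl)-3-(triethylsilyloxy)heptanal | O=CC[C@](O[Si](CC)(CC)CC)(C(C)C)CCC(C)=O | intermediate
5 | (S)-7,7-dimethoxy-5-(propan-2-yl)-5-(triethylsilyloxy)heptan-2-one | COC(OC)C[C@](O[Si](CC)(CC)CC)(C(C)C)CCC(C)=O | intermediate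
6 | triethyl phosphonoacetate | CCOC(=O)CP(=O)(OCC)OCC | starting material
7 | ethyl (2E,6S)-8,8-dimethoxy-3-methyl-6-(propan-2-yl)-6-(triethylsilyloxy)oct-2-enoate | COC(OC)C[C@](O[Si](CC)(CC)CC)(C(C)C)CC/C(C)=C/C(=O)OCC | intermediate
8 | 1-[(1E,5S)-7,7-dimethoxy-2-methyl-5-(propan-2-yl)-5-(triethylsilyloxy)hept-1-en-1-yl]cyclopropan-1-ol | COC(OC)C[C@](O[Si](CC)(CC)CC)(C(C)C)CC/C(C)=C/C1(O)CC1 | intermediate
9 | tert-butyldimethylsilyl ether of 8 | COC(OC)C[C@](O[Si](CC)(CC)CC)(C(C)C)CC/C(C)=C/C1(O[Si](C)(C)C(C)(C)C)CC1 | intermediate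
10 | (3S,6E)-7-[1-(tert-butyldimethylsilyloxy)cyclopropyl]-6-methyl-3-(propan-2-yl)-3-(triethylsilyloxy)hept-6-enal | O=CC[C@](O[Si](CC)(CC)CC)(C(C)C)CC/C(C)=C/C1(O[Si](C)(C)C(C)(C)C)CC1 | intermediate
11 | alkenyl nonaflate of 10 (C5=C6–ONf, E/Z mixture, C4 unchanged) | FC(F)(F)C(F)(F)C(F)(F)C(F)(F)S(=O)(=O)OC=C[C@](O[Si](CC)(CC)CC)(C(C)C)CC/C(C)=C/C1(O[Si](C)(C)C(C)(C)C)CC1 | intermediate
12 | (3R,6E)-7-[1-(tert-butyldimethylsilyloxy)cyclopropyl]-6-methyl-3-(propan-2-yl)-3-(triethylsilyloxy)hept-6-en-1-yne | C#C[C@](O[Si](CC)(CC)CC)(C(C)C)CC/C(C)=C/C1(O[Si](C)(C)C(C)(C)C)CC1 | intermediate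
13 | (1R,4R)-9-(tert-butyldimethylsilyloxy)-1-methyl-4-(propan-2-yl)-4-(triethylsilyloxy)bicyclo[5.3.0]deca-5,9-diene | C1CC=C2[C@](C)(CC[C@@]2(O[Si](CC)(CC)CC)C(C)C)C=C1O[Si](C)(C)C(C)(C)C | intermediate
14 | (1R,4R)-1-methyl-4-(propan-2-yl)-4-(triethylsilyloxy)bicyclo[5.3.0]dec-5-en-9-one | O=C1CCC=C2[C@](C)(CC[C@@]2(O[Si](CC)(CC)CC)C(C)C)C1 | intermediate
15 | 9,9-ethylenedioxy ketal of 14 | C1COC2(O1)CCC=C3[C@](C)(CC[C@@]3(O[Si](CC)(CC)CC)C(C)C)C2 | intermediate
16 | C6 alkylborane from 15 (boron on C6, H on C5, both trans to the C15 methyl) | C1C[C@H](B)[C@@H]2[C@](C)(CC[C@@]2(O[Si](CC)(CC)CC)C(C)C)CC13OCCO3 | intermediate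
17 | (1R,4R,5S,6S)-9,9-(ethylenedioxy)-1-methyl-4-(propan-2-yl)-4-(triethylsilyloxy)bicyclo[5.3.0]decan-6-ol | C1C[C@H](O)[C@@H]2[C@](C)(CC[C@@]2(O[Si](CC)(CC)CC)C(C)C)CC13OCCO3 | intermediate
18 | 4-hydroxybenzoic acid | O=C(O)c1ccc(O)cc1 | starting material
19 | triisopropylsilyl 4-(triisopropylsilyloxy)benzoate | CC(C)[Si](C(C)C)(C(C)C)OC(=O)c1ccc(O[Si](C(C)C)(C(C)C)C(C)C)cc1 | intermediate
20 | 4-(triisopropylsilyloxy)benzoic acid | O=C(O)c1ccc(O[Si](C(C)C)(C(C)C)C(C)C)cc1 | intermediate
21 | 6-O-[4-(triisopropylsilyloxy)benzoyl] ester of 17 | C1C[C@H](OC(=O)c4ccc(O[Si](C(C)C)(C(C)C)C(C)C)cc4)[C@@H]2[C@](C)(CC[C@@]2(O[Si](CC)(CC)CC)C(C)C)CC13OCCO3 | intermediate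
22 | (1R,4R,5S,6S)-1-methyl-9-oxo-4-(propan-2-yl)-4-(triethylsilyloxy)bicyclo[5.3.0]decan-6-yl 4-(triisopropylsilyloxy)benzoate | O=C1CC[C@H](OC(=O)c3ccc(O[Si](C(C)C)(C(C)C)C(C)C)cc3)[C@@H]2[C@](C)(CC[C@@]2(O[Si](CC)(CC)CC)C(C)C)C1 | intermediate
23 | C8=C9 trimethylsilyl enol ether of 22 | C[Si](C)(C)OC1=CC[C@H](OC(=O)c3ccc(O[Si](C(C)C)(C(C)C)C(C)C)cc3)[C@@H]2[C@](C)(CC[C@@]2(O[Si](CC)(CC)CC)C(C)C)C1 | intermediate
24 | 8-(dimethylaminomethyl) derivative of 22 (Mannich base, mixture at C8) | CN(C)CC1C[C@H](OC(=O)c3ccc(O[Si](C(C)C)(C(C)C)C(C)C)cc3)[C@@H]2[C@](C)(CC[C@@]2(O[Si](CC)(CC)CC)C(C)C)CC1=O | intermediate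
25 | methiodide of 24 | C[N+](C)(C)CC1C[C@H](OC(=O)c3ccc(O[Si](C(C)C)(C(C)C)C(C)C)cc3)[C@@H]2[C@](C)(CC[C@@]2(O[Si](CC)(CC)CC)C(C)C)CC1=O.[I-] | intermediate
26 | (1R,4R,5S,6S)-1-methyl-8-methylidene-9-oxo-4-(propan-2-yl)-4-(triethylsilyloxy)bicyclo[5.3.0]decan-6-yl 4-(triisopropylsilyloxy)benzoate | C=C1C[C@H](OC(=O)c3ccc(O[Si](C(C)C)(C(C)C)C(C)C)cc3)[C@@H]2[C@](C)(CC[C@@]2(O[Si](CC)(CC)CC)C(C)C)CC1=O | intermediate
27 | (1R,4R,5S,6S,9R)-9-hydroxy-1-methyl-8-methylidene-4-(propan-2-yl)-4-(triethylsilyloxy)bicyclo[5.3.0]decan-6-yl 4-(triisopropylsilyloxy)benzoate | C=C1C[C@H](OC(=O)c3ccc(O[Si](C(C)C)(C(C)C)C(C)C)cc3)[C@@H]2[C@](C)(CC[C@@]2(O[Si](CC)(CC)CC)C(C)C)C[C@H]1O | intermediate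
28 | (1R,4R,5S,6S,9R)-4,9-dihydroxy-1-methyl-8-methylidene-4-(propan-2-yl)bicyclo[5.3.0]decan-6-yl 4-hydroxybenzoate | C=C1C[C@H](OC(=O)c2ccc(O)cc2)[C@@H]2[C@](C)(CC[C@@]2(O)C(C)C)C[C@H]1O | target

**Step count and risks**

Total step count: 19 (18 on the main line, 1 for acid 20). Longest linear sequence: 18 steps from 1 to 28 (steps 1–12 and 14–19).

Steps most likely to fail:

Step 9. The relay of configuration from C4 to C1 may be weak, so that the alkyne adds to both faces of the C1=C10 alkene. The crowded trisubstituted alkene may also bind rhodium so slowly that cyclopropane isomerization competes. Fallback: stereocontrol is moved from the substrate to the reagent. Setting out from 12, the cycloaddition is run with a chiral cationic monovalent rhodium catalyst, [Rh((R)-BINAP)]SbF6 or its (S)-enantiomer, in 1,2-dichloroethane at 60–70 °C. This is a known way to impose the face of alkene coordination in (5+2) cycloadditions of tethered vinylcyclopropanes. The ligand enantiomer matched with the C4 centre is kept and the route is rejoined at 13. No new compound arises (F0).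

Step 12. Facial selectivity may be poor because the isopropyl group shields the face that must be attacked, and addition to an alkene flanked by two quaternary carbons may be slow. Fallback: the ring fusion is set by equilibration and the carbinol by thermodynamic reduction instead of kinetic facial control. Setting out from 15, hydroboration–oxidation is run to completion whatever its facial outcome. The undesired cis-fused 5,6-diepimeric alcohol F1 (alone or mixed with 17) is oxidized with Dess–Martin periodinane to the cis-fused C6 ketone F2. This is epimerized at C5 with DBU in toluene to the trans-fused C6 ketone F3, expected to be favoured because it moves C6 off the face of the isopropyl group. Dissolving-metal reduction (Li, liquid NH3, THF, t-BuOH, −78 °C) should then give the equatorial alcohol and return to the route at 17.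

Step 5. The conjugated ester may react sluggishly with the titanacyclopropane or suffer conjugate reduction or addition by the Grignard reagent. Fallback: the cyclopropane is built by carbenoid addition to a silyl dienol ether instead of by ester cyclopropanation. Setting out from 7, the ester is converted with MeNHOMe·HCl and iPrMgCl into Weinreb amide F4 and with MeMgBr into methyl enone F5. Kinetic enolization (LiN(iPr)2, THF, −78 °C) and trapping with TBSCl gives 2-silyloxydiene F6. Simmons–Smith cyclopropanation (Et2Zn, CH2I2, CH2Cl2, 0 °C), selective for the electron-rich enol ether double bond over the trisubstituted alkene, returns to the route at 9.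

Further compounds
F0 | step 9 | none | none
F1 | step 12 | cis-fused 5,6-diepimer of 17 (H-5 and 6-OH cis to the C15 methyl) | C1C[C@@H](O)[C@H]2[C@](C)(CC[C@@]2(O[Si](CC)(CC)CC)C(C)C)CC13OCCO3
F2 | step 12 | cis-fused C6 ketone (H-5 cis to the C15 methyl) | C1CC(=O)[C@H]2[C@](C)(CC[C@@]2(O[Si](CC)(CC)CC)C(C)C)CC13OCCO3
F3 | step 12 | trans-fused C6 ketone (H-5 trans to the C15 methyl) | C1CC(=O)[C@@H]2[C@](C)(CC[C@@]2(O[Si](CC)(CC)CC)C(C)C)CC13OCCO3
F4 | step 5 | (2E,6S)-N-methoxy-8,8-dimethoxy-N,3-dimethyl-6-(propan-2-yl)-6-(triethylsilyloxy)oct-2-enamide | COC(OC)C[C@](O[Si](CC)(CC)CC)(C(C)C)CC/C(C)=C/C(=O)N(C)OC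
F5 | step 5 | (3E,7S)-9,9-dimethoxy-4-methyl-7-(propan-2-yl)-7-(triethylsilyloxy)non-3-en-2-one | COC(OC)C[C@](O[Si](CC)(CC)CC)(C(C)C)CC/C(C)=C/C(C)=O
F6 | step 5 | 2-(tert-butyldimethylsilyloxy)-1,3-diene from F5 | COC(OC)C[C@](O[Si](CC)(CC)CC)(C(C)C)CC/C(C)=C/C(=C)O[Si](C)(C)C(C)(C)C
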